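**Retrosynthetic overview**

1. Ring B is bought as arene 1 and formylated (through iminium salt 2) to aldehyde 3; ring A is bought as gallacetophenone 4 and O-differentiated (through mono-MOM ether 5) to ketone 6.
2. Disconnection of the C2–C3 bond: Claisen–Schmidt union of 6 and 3 gives chalcone 7.
3. Ring C, the only ring built, is closed first at O1–C2 by oxa-Michael addition (chalcone isomerase mode) to flavanone 8.
4. Disconnection of the C3–aryl bond: ring B is then moved from C2 to C3 by an oxidative 1,2-aryl shift (isoflavone synthase mode), giving isoflavone 10 through its MOM ether 9.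
5. The only stereocentre is set last: one reduction cascade takes 10 through isoflavanone 11 and cis-isoflavan-4-ol 12 to the (S)-isoflavan 13 (isoflavone reductase, vestitone reductase and quinone methide reduction modes).

Assumption: the target is read from the SMILES as (3S)-7-hydroxy-8,2',3',4',5'-pentamethoxyisoflavan; flavonoid numbering (O1, C2, C3, C4; rings A, B, C) is used throughout.

**Route**

Step 1
Reactants: 1 1,2,3,4-tetramethoxybenzene
Product: 3 2,3,4,5-tetramethoxybenzaldehyde, via iminium salt 2 (not isolated)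
Conditions: POCl3, DMF, 75 °C; then H2O, 60 °C
Reagents that add atoms: N,N-dimethylformamide (CN(C)C=O); water (O)
Why: Vilsmeier–Haack formylation; the two free ring positions of 1 are equivalent and each is para to one methoxy group and ortho to another, so the chloroiminium electrophile gives a single iminium salt 2, which water hydrolyses to aldehyde 3.

Step 2
Reactants: 4 1-(2,3,4-trihydroxyphenyl)ethanone (gallacetophenone)
Product: 6 1-[2-hydroxy-3-methoxy-4-(methoxymethoxy)phenyl]ethanone, via mono-MOM ether 5 (not isolated)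
Conditions: MOMCl (1.0 equiv), K2CO3 (1.0 equiv), acetone, 0 °C; then MeI (1.1 equiv), K2CO3 (1.5 equiv), 45 °C
Reagents that add atoms: chloromethyl methyl ether (COCCl); iodomethane (CI)
Why: Williamson ether synthesis run in order of phenol acidity: the 4-OH (para to the acetyl group) is the most acidic and takes the single equivalent of MOMCl, the 3-OH is methylated next, and the 2-OH stays free because its hydrogen bond to the carbonyl group makes it the least reactive (the same order that gives 2-hydroxy-3,4-dimethoxyacetophenone on double methylation of 4).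

Step 3
Reactants: 6 1-[2-hydroxy-3-methoxy-4-(methoxymethoxy)phenyl]ethanone; 3 2,3,4,5-tetramethoxybenzaldehyde
Product: 8 (±)-8-methoxy-7-(methoxymethoxy)-2-(2,3,4,5-tetramethoxyphenyl)chroman-4-one, via chalcone 7 (not isolated)
Conditions: KOH (50% aq.), EtOH, 25 °C, 36 h; then AcOH to pH 6, reflux, 24 h
Reagents that add atoms: none
Why: Claisen–Schmidt (crossed aldol) condensation gives the (E)-chalcone 7, and the potassium acetate buffer formed on neutralisation then catalyses the 6-endo oxa-Michael addition of the 2'-phenol to the enone, closing ring C as the racemic flavanone 8 (its C2 centre is destroyed in step 4, so its configuration does not matter); the MOM ether is stable to both media.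

Step 4
Reactants: 8 (±)-8-methoxy-7-(methoxymethoxy)-2-(2,3,4,5-tetramethoxyphenyl)chroman-4-one
Product: 10 7-hydroxy-8-methoxy-3-(2,3,4,5-tetramethoxyphenyl)-4H-chromen-4-one, via MOM-protected isoflavone 9 (not isolated)
Conditions: PhI(OH)OTs (1.2 equiv), MeCN, reflux; then HCl (3 M), MeOH, 50 °C
Reagents that add atoms: none
Why: Hypervalent iodine-mediated oxidative 2,3-aryl migration of a flavanone: the enol of 8 is bound to trivalent iodine at C3 trans to the aryl group, the electron-rich tetramethoxyphenyl ring (ortho- and para-methoxy donors) shifts from C2 to C3 as PhI leaves, the O1-stabilised C2 cation loses the C3 proton to give chromone 9, and HCl/MeOH then cleaves the MOM acetal; ring A carries no free phenol while the oxidant is present.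

Step 5
Reactants: 10 7-hydroxy-8-methoxy-3-(2,3,4,5-tetramethoxyphenyl)-4H-chromen-4-one
Product: 13 (3S)-8-methoxy-3-(2,3,4,5-tetramethoxyphenyl)chroman-7-ol, via isoflavanone 11 (not isolated), via cis-isoflavan-4-ol 12 (not isolated)
Conditions: RuCl[(S,S)-TsDPEN](p-cymene) (3 mol %), HCO2H/Et3N (5:2), EtOAc, 45 °C; then evaporate, Et3SiH, CF3CO2H, CH2Cl2, −15 to 0 °C
Reagents that add atoms: none
Why: Noyori–Ikariya asymmetric transfer hydrogenation with dynamic kinetic resolution, then ionic hydrogenation: the divalent ruthenium hydride first reduces the C2=C3 bond to isoflavanone 11, whose acidic C3–H racemises in Et3N while the (S,S)-catalyst reduces only the (3S)-ketone, anti to the aryl group, to cis-(3S,4S)-12 and so fixes C3 as S; CF3CO2H then ionises the C4 alcohol para to the 7-OH (protonated para-quinone methide) and Et3SiH delivers hydride to C4 without touching C3.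

**Compound list**

1 | 1,2,3,4-tetramethoxybenzene | COc1ccc(OC)c(OC)c1OC | starting material
2 | N,N-dimethyl-1-(2,3,4,5-tetramethoxyphenyl)methaniminium dichlorophosphate | C[N+](C)=Cc1cc(OC)c(OC)c(OC)c1OC.[O-]P(=O)(Cl)Cl | intermediate
3 | 2,3,4,5-tetramethoxybenzaldehyde | COc1cc(C=O)c(OC)c(OC)c1OC | intermediate
4 | 1-(2,3,4-trihydroxyphenyl)ethanone (gallacetophenone) | CC(=O)c1ccc(O)c(O)c1O | starting material
5 | 1-[2,3-dihydroxy-4-(methoxymethoxy)phenyl]ethanone | CC(=O)c1ccc(OCOC)c(O)c1O | intermediate
6 | 1-[2-hydroxy-3-methoxy-4-(methoxymethoxy)phenyl]ethanone | CC(=O)c1ccc(OCOC)c(OC)c1O | intermediate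
7 | (E)-1-[2-hydroxy-3-methoxy-4-(methoxymethoxy)phenyl]-3-(2,3,4,5-tetramethoxyphenyl)prop-2-en-1-one | COCOc1ccc(C(=O)/C=C/c2cc(OC)c(OC)c(OC)c2OC)c(O)c1OC | intermediate
8 | (±)-8-methoxy-7-(methoxymethoxy)-2-(2,3,4,5-tetramethoxyphenyl)chroman-4-one (racemic) | COCOc1ccc2C(=O)CC(c3cc(OC)c(OC)c(OC)c3OC)Oc2c1OC | intermediate
9 | 8-methoxy-7-(methoxymethoxy)-3-(2,3,4,5-tetramethoxyphenyl)-4H-chromen-4-one | COCOc1ccc2c(=O)c(-c3cc(OC)c(OC)c(OC)c3OC)coc2c1OC | intermediate
10 | 7-hydroxy-8-methoxy-3-(2,3,4,5-tetramethoxyphenyl)-4H-chromen-4-one | Oc1ccc2c(=O)c(-c3cc(OC)c(OC)c(OC)c3OC)coc2c1OC | intermediate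
11 | 7-hydroxy-8-methoxy-3-(2,3,4,5-tetramethoxyphenyl)chroman-4-one (C3 racemising under the conditions) | Oc1ccc2C(=O)C(c3cc(OC)c(OC)c(OC)c3OC)COc2c1OC | intermediate
12 | (3S,4S)-8-methoxy-3-(2,3,4,5-tetramethoxyphenyl)chromane-4,7-diol (cis) | COc1cc([C@H]2COc3c(ccc(O)c3OC)[C@H]2O)c(OC)c(OC)c1OC | intermediate
13 | (3S)-8-methoxy-3-(2,3,4,5-tetramethoxyphenyl)chroman-7-ol | COc1cc([C@H]2COc3c(ccc(O)c3OC)C2)c(OC)c(OC)c1OC | target

**Step count and risks**

Total step count: 5. Longest linear sequence: 4 (step 1 or step 2, then steps 3, 4 and 5).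

Most likely to fail, first: step 4. The flavanone may be dehydrogenated to the flavone instead of rearranging, the oxidant may attack the electron-rich ring B (the 2',5'-dimethoxy pair), or the MOM group may fall off early and expose the guaiacol-type phenol. The fallback sets out from chalcone 7, isolated by acidification and filtration after the KOH stage of step 3, and comes back at 10. Chalcone 7 is treated with Tl(NO3)3·3H2O in MeOH/HC(OMe)3 at 25 °C; oxythallation of the enone and 1,2-aryl shift on the open chain give the dimethyl acetal 1-[2-hydroxy-3-methoxy-4-(methoxymethoxy)phenyl]-3,3-dimethoxy-2-(2,3,4,5-tetramethoxyphenyl)propan-1-one F1. Refluxing F1 in 10% HCl/MeOH closes ring C by acetal exchange with the 2'-phenol, eliminates methanol and removes the MOM group, giving 10. Here the aryl shift precedes ring closure and no flavanone enol is needed.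

Second: step 5. The free 7-hydroxyisoflavone may resist the conjugate reduction, and the C4 cation may lose the C3 proton (isoflav-3-ene) or take a hydride shift, eroding the ee. The fallback sets out from 10 and comes back at 13. NaBH4 in EtOH/THF at 50 °C reduces 10 to the stereo-undefined 8-methoxy-3-(2,3,4,5-tetramethoxyphenyl)chromane-4,7-diol F2. TsOH (cat.) in toluene at 80 °C dehydrates this to 8-methoxy-3-(2,3,4,5-tetramethoxyphenyl)-2H-chromen-7-ol F3. Asymmetric hydrogenation of the trisubstituted alkene with [Ir(cod)(tBu-PHOX)]BArF under H2 (50 bar) in CH2Cl2 then gives 13; the ligand antipode that gives the (S)-product is fixed in a test run. The stereocentre is set by face-selective alkene hydrogenation, so no C4 cation is formed.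

Third: step 3. The chalcone–flavanone equilibrium may lie poorly for the hindered, electron-rich ring B and leave mixtures. The fallback sets out from 6 (with 3) and comes back at 8. The dianion of 6 (LDA, 2.2 equiv, THF, −78 °C) adds to aldehyde 3 to give the aldol 3-hydroxy-1-[2-hydroxy-3-methoxy-4-(methoxymethoxy)phenyl]-3-(2,3,4,5-tetramethoxyphenyl)propan-1-one F4. Mitsunobu cyclodehydration of F4 (PPh3, DIAD, THF, 0 °C) closes ring C irreversibly by attack of the phenol on the activated benzylic carbon, giving 8.

**Further compounds**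

F1 | step 4 | 1-[2-hydroxy-3-methoxy-4-(methoxymethoxy)phenyl]-3,3-dimethoxy-2-(2,3,4,5-tetramethoxyphenyl)propan-1-one (racemic) | COCOc1ccc(C(=O)C(C(OC)OC)c2cc(OC)c(OC)c(OC)c2OC)c(O)c1OC
F2 | step 5 | 8-methoxy-3-(2,3,4,5-tetramethoxyphenyl)chromane-4,7-diol (racemic, mixture of diastereomers) | COc1cc(C2COc3c(ccc(O)c3OC)C2O)c(OC)c(OC)c1OC
F3 | step 5 | 8-methoxy-3-(2,3,4,5-tetramethoxyphenyl)-2H-chromen-7-ol | COc1cc(C2=Cc3ccc(O)c(OC)c3OC2)c(OC)c(OC)c1OC
F4 | step 3 | 3-hydroxy-1-[2-hydroxy-3-methoxy-4-(methoxymethoxy)phenyl]-3-(2,3,4,5-tetramethoxyphenyl)propan-1-one (racemic) | COCOc1ccc(C(=O)CC(O)c2cc(OC)c(OC)c(OC)c2OC)c(O)c1OC
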